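The runs were generated by integration for an exercise; scatter was added.

0.596 is the number we carry through this flask: the loading exponent n, or apparent order in second catalyst, the power with which product at a fixed time follows the loading of second catalyst.

| setting | larch | alder | flask |
|---|---|---|---|
| substrate | 0.050 M | 0.050 M | 0.050 M |
| gas | 3 mM (held) | 3 mM (held) | 3.0 mM (held) |
| free catalyst | 5 mol% | 5 mol% | 5 mol% |
| second catalyst | 2.5 mol% | 10 mol% | 5 mol% |
| remark | run made earlier | run made earlier |  |
| time |  |  | 10 min |

- larch (time / min: product / %): 1.33: 0; 3.00: 0; 4.00: 3; 6.00: 2; 8.00: 5; 10.0: 7
- alder (time / min: product / %): 1.33: 0; 3.00: 5; 4.00: 7; 6.00: 9; 8.00: 12; 10.0: 16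

(each reading ± 1.5 percentage points)

- the numbers in the tables scatter with a standard deviation of 1.5 percentage points
- at the start none of the gas is in solution

1. product at 10 min, in percent of the substrate charged
2. the change that raises the amount of product at 10 min, in percent of the substrate charged most ("none" if none brings more than 2 percentage points) (alpha / delta / gamma / none)
3. amount of product at 10 min, in percent of the substrate charged, after alpha

- alpha: doubling the saturation concentration of gas, all else as stated
- delta: doubling the transfer coefficient of the gas, all else as stated
- gamma: doubling the amount of free catalyst, all else as stated

1. The larch and alder runs are charged alike but for one setting. They share substrate, gas and free catalyst and differ in second catalyst, 2.5 mol% against 10 mol%. At 10.0 min the larch run holds 7 % product and the alder run 16 %, each a reading that scatters by 1.5 percentage points.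

2. So 4.00 times the loading gives 2.29 times the product, and n is the logarithm of the second ratio over the logarithm of the first.

3. The alder run ends at less than the 28.0 % that proportion to the larch run gives. So, as with two time constants in series, some stage besides the one using second catalyst holds the product back. These readings do not name it.

4. The flask, at 5 mol%, has twice the larch loading, so we join the two ends by the power n and reckon 10.6 %. Both runs held gas and free catalyst fixed, so n tells us nothing about alpha, delta or gamma, and we commit to a number for y.

5. The forecast gives 11.5 %, higher than our figure, and names alpha with 21 %, arguing that “Doubling saturation raises both transfer and reaction driving force”.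

6. The flask gives 11.0 %. The change alpha brings the largest gain, 7.9 points, against 2.3 points for gamma and 0.61 points for delta, and it reaches 18.9 %.

    substrate + free catalyst ⇌ free catalyst + intermediate (K = 0.290, k = 0.500 M⁻¹ s⁻¹)
    partner + second catalyst + intermediate → second catalyst + product (k = 210 M⁻² s⁻¹)
    gas ⇌ partner, rate k3*(csat - [partner]) (kL = 0.0300 s⁻¹)

Now take the neighbour flask with 2 mol% of second catalyst, all else as in this flask. The same reckoning from the larch run gives 6.13 %, a small step outside the two ends, and the neighbour flask gives 5.21 %. Between the neighbour flask and this flask the exponent comes to 0.816, above n. In the neighbour flask c(intermediate) stands at 19.1 % of the substrate charged, against 16.3 % in this flask.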